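A small charge of initiator, 8.80 % of the free monomer put in, has to carry that monomer into chains against a protic impurity worth 50.0 % of it.

    protic impurity + free monomer → quenched substrate (k1 = 0.0013 M⁻¹ s⁻¹)
    living end + transfer agent → dead chain (k2 = 0.22 M⁻¹ s⁻¹)
    free monomer + living end → monomer in chains + living end, rate k3*[living end]*[free monomer] (k3 = 0.0080 M⁻¹ s⁻¹)
    free monomer + initiator → living end + monomer in chains (k4 = 0.016 M⁻¹ s⁻¹)

| flask | free monomer | transfer agent | protic impurity | initiator | time | remark |
|---|---|---|---|---|---|---|
| green | 0.050 M (fed, over 2.40 d) | 0.500 mM | 0.0250 M | 4.4 mM | 3.0 d | all but free monomer at the start; free monomer goes in evenly over 2.40 d, the run ends at 3.0 d |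
| blue | 0.050 M | 0.500 mM | 0.0250 M | 4.4 mM |  | a single well-mixed tank run continuously and read at steady state, 3.0 d in it on average |
| teal | 0.050 M | 0.500 mM | 0.0250 M | 4.4 mM | 3.0 d | plug flow through a tube for 3.0 d, no back-mixing |
| ochre | 0.050 M | 0.500 mM | 0.0250 M | 4.4 mM | 3.0 d | everything together in a closed stirred flask, run for 3.0 d |

* the set-up with the highest amount of monomer in chains at the outlet or at the end, in percent of the free monomer put in ("none" if the first two lie within 2 percentage points) (green / blue / teal / ochre / none)
* amount of monomer in chains at the outlet or at the end, in percent of the free monomer put in, green
* amount of monomer in chains at the outlet or at the end, in percent of the free monomer put in, blue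
* amount of monomer in chains at the outlet or at the end, in percent of the free monomer put in, teal
* amount of monomer in chains at the outlet or at the end, in percent of the free monomer put in, ochre

- the stated concentrations are those of everything mixed, before any reaction; amounts are the same in each set-up
- the feed brings no volume worth counting
- run time (green): 3.0 d

My first estimate for ochre is the share at the start, with initiator and impurity competing for the same free monomer, which gives the chain side 68.4 %. The objection comes at once: the initiator does not last. Its constant beats the impurity's by a selectivity factor of 12.3, so in ochre, by the time the impurity has fallen by a natural log of 0.5, the initiator stands at 0.213 % of its charge. After that, chains grow through living ends, with a constant half that of the initiator step.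

So I divide one rate by another. I take as a clock x, the natural log of the impurity's fall, which runs in step with free monomer. Dividing the rate of chain growth by the rate of x cancels both free monomer and time. The transfer agent can take 0.500 mM of the ends, and the half-life of living ends by that step, with the agent as charged, 0.073 d, is shorter than the 3.0 d run, so I charge that whole loss from the outset. That leaves the chain gain per unit of clock, the living ends' constant and amount over the impurity's constant and the monomer charge, 0.480. The initiator's burn-off adds a fixed 4.40 % of the charge.

Chains are then that offset plus the gain times x, and quenched substrate climbs towards a ceiling of 50.0 % of the charge, that ceiling multiplied by one minus the exponential of minus x. But do these two fill the charge by the end of ochre? The living ends by themselves give 8.09 natural logs of monomer decay in 3.0 d, leaving 0.0307 %, so I set the sum to the whole charge. Solving by steps from x of 1 gives 1.24, then 1.25. My sum puts chains at 64.3 % in ochre, and at the same figure in teal, where each slice spends the same time as the closed flask.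

The forecast gives 63.4 %, 64.7 %, 64.4 % and 64.4 % for green, blue, teal and ochre, and none as the best, with this ground: “the split between chains and quenched substrate barely depends on the vessel”.

The flask gives 63.4 %, 64.6 %, 64.5 % and 64.5 % in that order, and none as the best, so ochre stands 0.20 percentage points above my sum. Green ends with 1.29 % of its free monomer still unreacted. Taking that remainder out of the sum for green moves the clock back to 1.23, and the same gain of 0.480 with the same offset puts green at 63.4 %, beside its 63.4 %.

All constants were set for the occasion; the result is computed.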